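**Retrosynthetic overview**
- Last C–C disconnection: the C8–CH2 bond, made by Friedel–Crafts benzylation of acylphloroglucinol 23 with the 8-(methoxymethyl)flavan 18. C8 is reached regioselectively through the 8-bromide, and all benzyl ethers fall in one final hydrogenolysis.
- C2 and C3 are set together by reagent-controlled syn hydroboration of the achiral flav-2-ene 12, which comes from base isomerization of the racemic flav-3-ene 11.
- Ring C of 11 is disconnected to aryne 8 (C4a≡C8a of ring A) and cinnamaldehyde 7: aryne/C=O (2+2) addition forms O1–C8a and C4–C4a, then 4π opening and oxa-6π closure form O1–C2.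
- Enabling feature: O1 and C4 sit on adjacent carbons (C8a, C4a) of the phloroglucinol-type ring A, whose C5 oxygen next to C4a polarizes the aryne so that oxygen adds at C8a. The chain O1–C2(aryl)–C3–C4 is a cinnamaldehyde at the aldehyde oxidation level.
- Ring order: rings A, B and the acylphloroglucinol ring are bought as arenes; ring C is the only ring built (step 4).

Key step: step 4

Remark: flavan numbering is used throughout (O1, C2, C3, C4, C4a, C5–C8, C8a; ring A = benzo ring, ring B = 2-aryl ring, ring C = pyran ring). Compounds 1, 6 and 19 and all reagents are taken as commercial.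

**Route**

Step 1
Reactants: 1 3,5-bis(benzyloxy)phenol
Product: 2 3,5-bis(benzyloxy)-2-bromophenol
Conditions: NBS (1.0 equiv), CH2Cl2, −78 °C → 0 °C
Reagents that add atoms: N-bromosuccinimide O=C1CCC(=O)N1Br
Why: Electrophilic aromatic bromination of a phloroglucinol-type phenol, expected ortho to the free hydroxyl (hydrogen-bonded delivery of NBS at low temperature, the para carbon being flanked by two benzyloxy groups); the two ortho carbons are equivalent, so one monobromide should form.

Step 2
Reactants: 2 3,5-bis(benzyloxy)-2-bromophenol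
Product: 5 3,5-bis(benzyloxy)-2-(trimethylsilyl)phenyl trifluoromethanesulfonate, via aryl trimethylsilyl ether 3 (not isolated), via lithium 2-silylphenoxide 4 (not isolated)
Conditions: HMDS, THF, 70 °C, then evaporation; n-BuLi (1.1 equiv), THF, −78 °C; Tf2O (1.2 equiv), −78 °C → 0 °C
Reagents that add atoms: hexamethyldisilazane C[Si](C)(C)N[Si](C)(C)C; trifluoromethanesulfonic anhydride O=S(=O)(OS(=O)(=O)C(F)(F)F)C(F)(F)F; n-butyllithium [Li]CCCC (lithium of intermediate 4 only)
Why: O-silylation, bromine–lithium exchange and anionic 1,3 O→C silyl shift (retro-Brook rearrangement) put the silyl group where bromine stood, and the lithium phenoxide set free is triflated in the same flask to give a Kobayashi-type aryne precursor.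

Step 3
Reactants: 6 3,4-bis(benzyloxy)benzaldehyde
Product: 7 (E)-3-[3,4-bis(benzyloxy)phenyl]prop-2-enal
Conditions: Ph3P=CHCHO (1.1 equiv), toluene, 80 °C
Reagents that add atoms: (triphenylphosphoranylidene)acetaldehyde O=CC=P(c1ccccc1)(c1ccccc1)c1ccccc1
Why: Wittig olefination with a stabilized formylmethylene ylide, which should give the (E)-enal, the small excess limiting a second homologation.

Step 4
Reactants: 5 3,5-bis(benzyloxy)-2-(trimethylsilyl)phenyl trifluoromethanesulfonate; 7 (E)-3-[3,4-bis(benzyloxy)phenyl]prop-2-enal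
Product: 11 racemic 5,7-bis(benzyloxy)-2-[3,4-bis(benzyloxy)phenyl]-2H-chromene, via aryne 8 (not isolated), via benzoxete 9 (not isolated), via ortho-quinone methide 10 (not isolated)
Conditions: CsF (3 equiv), MeCN, 40 °C, slow addition of 5 to 7 (2 equiv)
Reagents that add atoms: none
Why: Fluoride-induced 1,2-elimination of 5 gives aryne 8, whose C4a≡C8a bond is polarized by the C5 benzyloxy group next to C4a, so the carbonyl oxygen of 7 (made more nucleophilic by the para-benzyloxy cinnamyl system) adds at C8a and the aryl anion left at C4a closes on the oxocarbenium carbon, a stepwise (2+2) addition across C=O that forms O1–C8a and C4–C4a and gives benzoxete 9. Ring strain drives conrotatory 4π ring-opening of 9 to ortho-quinone methide 10, and a thermal disrotatory oxa-6π electrocyclization then closes ring C through O1–C2 and restores the aromaticity of ring A. The closest known reaction type is the annulation of arynes from ortho-silylaryl triflates with cinnamaldehydes to 2-aryl-2H-chromenes, related to aryne insertion into the C=O bond of aldehydes and formamides. The only new stereocentre, C2, is formed without control as a racemate, which is accepted because step 5 removes it. The step needs site selectivity on the unsymmetrical aryne, secured by the inductive and distortion effect of C5–O and by the unhindered C8a (C8–H), and chemoselectivity for C=O over the C=C bond and over a second aryne, secured by the aldehyde function, the excess of 7 and the slow release of 8.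

Step 5
Reactants: 11 racemic 5,7-bis(benzyloxy)-2-[3,4-bis(benzyloxy)phenyl]-2H-chromene
Product: 12 5,7-bis(benzyloxy)-2-[3,4-bis(benzyloxy)phenyl]-4H-chromene
Conditions: KOtBu (0.3 equiv), DMSO–THF, 20 °C, argon; pH 7 buffer
Reagents that add atoms: none
Why: Base-mediated 1,3-prototropic shift of an allyl ether to an enol ether (the KOtBu/DMSO allyl-to-propenyl ether isomerization): C2–H is allylic, benzylic and α to oxygen, and reprotonation of the delocalized anion at C4 should give the trisubstituted C2=C3 enol ether conjugated with ring B and O1 as the thermodynamic isomer, so the uncontrolled C2 stereocentre disappears.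

Step 6
Reactants: 12 5,7-bis(benzyloxy)-2-[3,4-bis(benzyloxy)phenyl]-4H-chromene
Product: 14 (2R,3S)-5,7-bis(benzyloxy)-2-[3,4-bis(benzyloxy)phenyl]chroman-3-ol (tetra-O-benzyl-(+)-catechin), via alkyl(isopinocampheyl)borane 13 (not isolated)
Conditions: IpcBH2 derived from (+)-α-pinene (dIpcBH2, stock solution in Et2O, 1.3 equiv), THF, −25 °C; then NaOH, H2O2, 0 → 20 °C
Reagents that add atoms: hydrogen peroxide OO; monoisopinocampheylborane C[C@H]1[C@H](B)C[C@@H]2C[C@H]1C2(C)C (boron and terpene of intermediate 13 only)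
Why: Brown asymmetric hydroboration of a trisubstituted cyclic alkene: boron adds to C3 (β to O1, away from the aryl-bearing C2) and hydrogen to C2 on the same face, which fixes the 2,3-trans relation, and the reagent from (+)-α-pinene is expected, by analogy with 1-arylcycloalkenes that give (1S)-trans-2-arylcycloalkanols, to choose the face leading to 2R,3S, oxidation then proceeding with retention.

Step 7
Reactants: 14 (2R,3S)-5,7-bis(benzyloxy)-2-[3,4-bis(benzyloxy)phenyl]chroman-3-ol
Product: 15 (2R,3S)-5,7-bis(benzyloxy)-2-[3,4-bis(benzyloxy)phenyl]-8-bromochroman-3-ol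
Conditions: NBS (1.0 equiv), CH2Cl2, −78 °C → 0 °C
Reagents that add atoms: N-bromosuccinimide O=C1CCC(=O)N1Br
Why: Electrophilic bromination of ring A, which in 5,7-di-O-benzyl flavan-3-ols goes to C8 (flanked by the tied-back ring oxygen O1 and one benzyloxy group) in preference to C6 (between two benzyloxy groups).

Step 8
Reactants: 15 (2R,3S)-5,7-bis(benzyloxy)-2-[3,4-bis(benzyloxy)phenyl]-8-bromochroman-3-ol
Product: 16 (2R,3S)-3,5,7-tris(benzyloxy)-2-[3,4-bis(benzyloxy)phenyl]-8-bromochromane
Conditions: NaH, BnBr, DMF, 0 → 20 °C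
Reagents that add atoms: benzyl bromide BrCc1ccccc1
Why: Williamson etherification of the secondary alcohol, needed because a free hydroxyl would quench the aryllithium of step 9; this benzyl ether leaves with the others in step 15.

Step 9
Reactants: 16 (2R,3S)-3,5,7-tris(benzyloxy)-2-[3,4-bis(benzyloxy)phenyl]-8-bromochromane
Product: 18 (2R,3S)-3,5,7-tris(benzyloxy)-2-[3,4-bis(benzyloxy)phenyl]-8-(methoxymethyl)chromane, via 8-lithio flavan 17 (not isolated)
Conditions: n-BuLi (1.1 equiv), THF, −78 °C; MOMCl (1.5 equiv), −78 → 0 °C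
Reagents that add atoms: chloromethyl methyl ether COCCl; n-butyllithium [Li]CCCC (lithium of intermediate 17 only)
Why: Bromine–lithium exchange gives an aryllithium stabilized by two ortho oxygen atoms, which is alkylated by the very reactive α-chloro ether to give a benzylic methyl ether, a latent 2,4,6-trioxygenated benzyl cation.

Step 10
Reactants: 19 2,4,6-trihydroxytoluene
Product: 20 1-(2,4,6-trihydroxy-3-methylphenyl)ethanone
Conditions: Ac2O (1.05 equiv), BF3·OEt2 (3 equiv), 1,4-dioxane, 20 → 60 °C; then aq. NaOAc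
Reagents that add atoms: acetic anhydride CC(=O)OC(C)=O
Why: Friedel–Crafts C-acylation of a phloroglucinol under BF3 (O-acetate, then Fries-type migration); the two free ring carbons of 19 are equivalent, so only one monoketone can form.

Step 11
Reactants: 20 1-(2,4,6-trihydroxy-3-methylphenyl)ethanone
Product: 21 1-[4,6-bis(benzyloxy)-2-hydroxy-3-methylphenyl]ethanone
Conditions: BnBr (2.1 equiv), K2CO3, DMF, 20 °C
Reagents that add atoms: benzyl bromide BrCc1ccccc1
Why: Regioselective O-alkylation: the para hydroxyl and the less hindered ortho hydroxyl (next to the ring C–H) should react, while the ortho hydroxyl between acetyl and methyl stays behind, hindered and hydrogen-bonded to the carbonyl.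

Step 12
Reactants: 21 1-[4,6-bis(benzyloxy)-2-hydroxy-3-methylphenyl]ethanone
Product: 22 1-[4,6-bis(benzyloxy)-2-methoxy-3-methylphenyl]ethanone
Conditions: MeI (5 equiv), K2CO3, DMF, 50 °C
Reagents that add atoms: iodomethane CI
Why: Williamson methylation of the remaining chelated phenol under forcing conditions, with a carbonate base that does not enolize the ketone towards C-methylation.

Step 13
Reactants: 22 1-[4,6-bis(benzyloxy)-2-methoxy-3-methylphenyl]ethanone
Product: 23 1-(4,6-dihydroxy-2-methoxy-3-methylphenyl)ethanone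
Conditions: H2 (1 atm), Pd/C, EtOAc–MeOH, 20 °C
Reagents that add atoms: none
Why: Hydrogenolysis of aryl benzyl ethers, under which the hydrogen-bonded aryl ketone and the methyl ether are stable.

Step 14
Reactants: 18 (2R,3S)-3,5,7-tris(benzyloxy)-2-[3,4-bis(benzyloxy)phenyl]-8-(methoxymethyl)chromane; 23 1-(4,6-dihydroxy-2-methoxy-3-methylphenyl)ethanone
Product: 24 1-[3-{[(2R,3S)-3,5,7-tris(benzyloxy)-2-[3,4-bis(benzyloxy)phenyl]chroman-8-yl]methyl}-2,4-dihydroxy-6-methoxy-5-methylphenyl]ethanone
Conditions: BF3·OEt2 (1 equiv), 23 (3 equiv), CH2Cl2–Et2O, −20 → 0 °C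
Reagents that add atoms: none
Why: Friedel–Crafts benzylation: BF3 ionizes the benzylic methyl ether to a cation stabilized by O1, C7–O and C5–O, which is captured by the only free ring carbon of 23 (between its two hydroxyls), C-alkylation being the outcome expected under acid and the stereocentres not being involved.

Step 15
Reactants: 24 1-[3-{[(2R,3S)-3,5,7-tris(benzyloxy)-2-[3,4-bis(benzyloxy)phenyl]chroman-8-yl]methyl}-2,4-dihydroxy-6-methoxy-5-methylphenyl]ethanone
Product: 25 Pilosanol N
Conditions: H2 (1 atm), Pd(OH)2/C, THF–MeOH, 20 °C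
Reagents that add atoms: none
Why: Global hydrogenolysis of five benzyl ethers; the diarylmethane, the chelated acetyl group, the aryl methyl ether and the C2–O1 bond of the flavan are expected to survive at 1 atm, as in debenzylations of catechin derivatives.

**Compound list**
1 | 3,5-bis(benzyloxy)phenol | Oc1cc(OCc2ccccc2)cc(OCc2ccccc2)c1 | starting material
2 | 3,5-bis(benzyloxy)-2-bromophenol | Oc1cc(OCc2ccccc2)cc(OCc2ccccc2)c1Br | intermediate
3 | [3,5-bis(benzyloxy)-2-bromophenoxy]trimethylsilane (formed in the flask, not isolated) | C[Si](C)(C)Oc1cc(OCc2ccccc2)cc(OCc2ccccc2)c1Br | intermediate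
4 | lithium 3,5-bis(benzyloxy)-2-(trimethylsilyl)phenoxide (formed in the flask, not isolated) | [Li+].[O-]c1cc(OCc2ccccc2)cc(OCc2ccccc2)c1[Si](C)(C)C | intermediate
5 | 3,5-bis(benzyloxy)-2-(trimethylsilyl)phenyl trifluoromethanesulfonate | O=S(=O)(Oc1cc(OCc2ccccc2)cc(OCc2ccccc2)c1[Si](C)(C)C)C(F)(F)F | intermediate
6 | 3,4-bis(benzyloxy)benzaldehyde | O=Cc1ccc(OCc2ccccc2)c(OCc2ccccc2)c1 | starting material
7 | (E)-3-[3,4-bis(benzyloxy)phenyl]prop-2-enal | O=C/C=C/c1ccc(OCc2ccccc2)c(OCc2ccccc2)c1 | intermediate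
8 | 3,5-bis(benzyloxy)benzyne (formed in the flask, not isolated) | C1(OCc2ccccc2)=CC(OCc2ccccc2)=CC#C1 | intermediate
9 | racemic 3,5-bis(benzyloxy)-2-[(E)-2-(3,4-bis(benzyloxy)phenyl)ethenyl]-2H-1-benzoxete (formed in the flask, not isolated) | O1c2cc(OCc3ccccc3)cc(OCc3ccccc3)c2C1/C=C/c1ccc(OCc2ccccc2)c(OCc2ccccc2)c1 | intermediate
10 | 3,5-bis(benzyloxy)-6-[(2E)-3-(3,4-bis(benzyloxy)phenyl)prop-2-en-1-ylidene]cyclohexa-2,4-dien-1-one, the chain syn to C=O in the isomer that closes (formed in the flask, not isolated) | O=C1C=C(OCc2ccccc2)C=C(OCc2ccccc2)C1=C/C=C/c1ccc(OCc2ccccc2)c(OCc2ccccc2)c1 | intermediate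
11 | racemic 5,7-bis(benzyloxy)-2-[3,4-bis(benzyloxy)phenyl]-2H-chromene | c1ccccc1COc1cc(OCc2ccccc2)c2C=CC(c3ccc(OCc4ccccc4)c(OCc4ccccc4)c3)Oc2c1 | intermediate
12 | 5,7-bis(benzyloxy)-2-[3,4-bis(benzyloxy)phenyl]-4H-chromene (achiral) | c1ccccc1COc1cc(OCc2ccccc2)c2CC=C(c3ccc(OCc4ccccc4)c(OCc4ccccc4)c3)Oc2c1 | intermediate
13 | 2,3-trans 3-[(isopinocampheyl)boryl]-5,7-bis(benzyloxy)-2-[3,4-bis(benzyloxy)phenyl]chromane, boron where the 3-hydroxyl of 14 will stand (formed in the flask, not isolated) | C[C@H]1[C@H](B[C@H]3Cc4c(OCc5ccccc5)cc(OCc5ccccc5)cc4O[C@@H]3c3ccc(OCc4ccccc4)c(OCc4ccccc4)c3)C[C@@H]2C[C@H]1C2(C)C | intermediate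
14 | (2R,3S)-5,7-bis(benzyloxy)-2-[3,4-bis(benzyloxy)phenyl]chroman-3-ol | c1ccccc1COc1cc(OCc2ccccc2)c2c(c1)O[C@H](c1ccc(OCc3ccccc3)c(OCc3ccccc3)c1)[C@@H](O)C2 | intermediate
15 | (2R,3S)-5,7-bis(benzyloxy)-2-[3,4-bis(benzyloxy)phenyl]-8-bromochroman-3-ol | c1ccccc1COc1cc(OCc2ccccc2)c2c(c1Br)O[C@H](c1ccc(OCc3ccccc3)c(OCc3ccccc3)c1)[C@@H](O)C2 | intermediate
16 | (2R,3S)-3,5,7-tris(benzyloxy)-2-[3,4-bis(benzyloxy)phenyl]-8-bromochromane | c1ccccc1COc1cc(OCc2ccccc2)c2c(c1Br)O[C@H](c1ccc(OCc3ccccc3)c(OCc3ccccc3)c1)[C@@H](OCc1ccccc1)C2 | intermediate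
17 | (2R,3S)-3,5,7-tris(benzyloxy)-2-[3,4-bis(benzyloxy)phenyl]chroman-8-yllithium (formed in the flask, not isolated) | c1ccccc1COc1cc(OCc2ccccc2)c2c(c1[Li])O[C@H](c1ccc(OCc3ccccc3)c(OCc3ccccc3)c1)[C@@H](OCc1ccccc1)C2 | intermediate
18 | (2R,3S)-3,5,7-tris(benzyloxy)-2-[3,4-bis(benzyloxy)phenyl]-8-(methoxymethyl)chromane | c1ccccc1COc1cc(OCc2ccccc2)c2c(c1COC)O[C@H](c1ccc(OCc3ccccc3)c(OCc3ccccc3)c1)[C@@H](OCc1ccccc1)C2 | intermediate
19 | 2,4,6-trihydroxytoluene | Cc1c(O)cc(O)cc1O | starting material
20 | 1-(2,4,6-trihydroxy-3-methylphenyl)ethanone | CC(=O)c1c(O)cc(O)c(C)c1O | intermediate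
21 | 1-[4,6-bis(benzyloxy)-2-hydroxy-3-methylphenyl]ethanone | CC(=O)c1c(OCc2ccccc2)cc(OCc2ccccc2)c(C)c1O | intermediate
22 | 1-[4,6-bis(benzyloxy)-2-methoxy-3-methylphenyl]ethanone | CC(=O)c1c(OCc2ccccc2)cc(OCc2ccccc2)c(C)c1OC | intermediate
23 | 1-(4,6-dihydroxy-2-methoxy-3-methylphenyl)ethanone | CC(=O)c1c(O)cc(O)c(C)c1OC | intermediate
24 | 1-[3-{[(2R,3S)-3,5,7-tris(benzyloxy)-2-[3,4-bis(benzyloxy)phenyl]chroman-8-yl]methyl}-2,4-dihydroxy-6-methoxy-5-methylphenyl]ethanone | c1ccccc1COc1cc(OCc2ccccc2)c2c(c1Cc3c(O)c(C)c(OC)c(C(C)=O)c3O)O[C@H](c1ccc(OCc3ccccc3)c(OCc3ccccc3)c1)[C@@H](OCc1ccccc1)C2 | intermediate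
25 | Pilosanol N | COc1c(C)c(O)c(Cc2c(O)cc(O)c3c2O[C@H](c2ccc(O)c(O)c2)[C@@H](O)C3)c(O)c1C(C)=O | target

**Step count and risks**

Total: 15 steps. Longest linear sequence: 10 steps (1, 2, 4, 5, 6, 7, 8, 9, 14, 15).

Steps most likely to fail:

Risk at step 4. The carbonyl oxygen may add to the wrong aryne carbon, or the aryne may be consumed by the product chromene or by the C=C bond of 7. The fallback sets out from phenol 1 and enal 7 and comes back at 11. Heating 1 and 7 with phenylboronic acid (PhB(OH)2) and a little acetic acid in toluene with azeotropic removal of water should give the 2-phenyl-4H-1,3,2-benzodioxaborin F1. The boron template forces attack at the carbon ortho to the hydroxyl, and the two ortho carbons of 1 are equivalent. F1 should fragment thermally to ortho-quinone methide 10, which closes to 11 as in the main route. This fallback keeps the phenol oxygen of 1 as O1 and forms C4–C4a and O1–C2.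

Risk at step 5. The prototropic shift may stop at a mixture of 11 and 12, or the delocalized anion may be oxidized or open ring C. The fallback sets out from 11 and comes back at 14, passing by 12 and 13. It is a kinetic resolution of racemic 11 by copper-catalysed asymmetric protoboration (CuCl, NaOtBu, an enantiopure bisphospholane ligand of the Ph-BPE type, B2pin2 in about half an equivalent, MeOH, THF, 0 °C). The boryl–copper species adds to the styrene-type C3=C4 bond with boron at C3, anti to the C2 aryl group. The ligand antipode is chosen so that the enantiomer of 11 with the C2 geometry of 14 reacts faster. This should give the 2,3-trans 3-(pinacolboryl)flavan F2, which is separated from the unreacted chromene and oxidized (NaBO3, THF–H2O) to 14.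

Risk at step 6. The chiral borane may discriminate the faces of the enol ether poorly, or the β-aryloxy borane may be lost by elimination during the long reaction time. The fallback sets out from 12 and comes back at 14. Fast hydroboration with BH3·SMe2 at 0 °C and immediate oxidation (NaOH, H2O2) should give the racemic 2,3-trans flavan-3-ol F3. Esterification with (S)-2-methoxy-2-phenylacetic acid (DCC, DMAP, CH2Cl2) gives the diastereomeric esters, the (2R,3S) ester F4 and the (2S,3R) ester F5, which are separated by chromatography or crystallization. Hydrolysis of F4 (LiOH, THF–H2O) returns 14.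

**Further compounds**
F1 | step 4 | 5,7-bis(benzyloxy)-4-[(E)-2-(3,4-bis(benzyloxy)phenyl)ethenyl]-2-phenyl-4H-1,3,2-benzodioxaborinine (racemic) | c1ccccc1B1Oc2cc(OCc3ccccc3)cc(OCc3ccccc3)c2C(/C=C/c2ccc(OCc3ccccc3)c(OCc3ccccc3)c2)O1
F2 | step 5 | 2,3-trans 5,7-bis(benzyloxy)-2-[3,4-bis(benzyloxy)phenyl]-3-(4,4,5,5-tetramethyl-1,3,2-dioxaborolan-2-yl)chromane, boron where the 3-hydroxyl of 14 will stand | CC1(C)OB(OC1(C)C)[C@H]1Cc2c(OCc3ccccc3)cc(OCc3ccccc3)cc2O[C@@H]1c1ccc(OCc2ccccc2)c(OCc2ccccc2)c1
F3 | step 6 | racemic 2,3-trans-5,7-bis(benzyloxy)-2-[3,4-bis(benzyloxy)phenyl]chroman-3-ol (both enantiomers) | c1ccccc1COc1cc(OCc2ccccc2)c2c(c1)O[C@H](c1ccc(OCc3ccccc3)c(OCc3ccccc3)c1)[C@@H](O)C2.c1ccccc1COc1cc(OCc2ccccc2)c2c(c1)O[C@@H](c1ccc(OCc3ccccc3)c(OCc3ccccc3)c1)[C@H](O)C2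
F4 | step 6 | (2R,3S)-5,7-bis(benzyloxy)-2-[3,4-bis(benzyloxy)phenyl]chroman-3-yl (S)-2-methoxy-2-phenylacetate | c1ccccc1COc1cc(OCc2ccccc2)c2c(c1)O[C@H](c1ccc(OCc3ccccc3)c(OCc3ccccc3)c1)[C@@H](OC(=O)[C@@H](OC)c1ccccc1)C2
F5 | step 6 | (2S,3R)-5,7-bis(benzyloxy)-2-[3,4-bis(benzyloxy)phenyl]chroman-3-yl (S)-2-methoxy-2-phenylacetate | c1ccccc1COc1cc(OCc2ccccc2)c2c(c1)O[C@@H](c1ccc(OCc3ccccc3)c(OCc3ccccc3)c1)[C@H](OC(=O)[C@@H](OC)c1ccccc1)C2
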